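Your flask holds 0.700 mM of pre-initiator, and the chain count starts from that number. Average length is by definition monomer in chains over chains begun, so you need both counts at the asked time. I take one chain per unit of pre-initiator.

the same everywhere: free monomer 0.14 M
- beta: pre-initiator 0.5 mol%; impurity 0.32 mM; run made earlier
- epsilon: pre-initiator 0.5 mol%; impurity 0.51 mM; run made earlier
- zeta: pre-initiator 1 mol%; impurity 0.23 mM; run made earlier
- flask: pre-initiator 0.5 mol%; impurity 0.23 mM; time 50 min

| run | time / min | monomer in chains / % | free monomer / % |
|---|---|---|---|
| beta | 12.0 | 2.0 | 97.1 |
| beta | 25.0 | 5.1 | 92.7 |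
| beta | 40.0 | 9.6 | 90.1 |
| beta | 50.0 | 12.7 | 87.7 |
| epsilon | 6.00 | 0.7 | 101.5 |
| epsilon | 20.0 | 4.8 | 99.0 |
| epsilon | 30.0 | 5.2 | 94.0 |
| epsilon | 50.0 | 11.9 | 88.8 |
| zeta | 6.00 | 0 | 99.0 |
| zeta | 20.0 | 10.1 | 91.8 |
| zeta | 30.0 | 14.6 | 86.4 |
| zeta | 50.0 | 30.1 | 70.5 |

(readings scatter by 1 percentage point)

- the average divides the monomer in chains by the number of chains begun, living and dead together
- the earlier runs do not show the number of chains; that part of a forecast is a guess

1. whether the average number of monomer units in a chain (chains begun, living or dead) reaches 200 by 50 min (yes / no)
2. average number of monomer units in a chain (chains begun, living or dead) at 50 min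

I keep the books like this. The credit is the charge. The debit is the impurity, 0.23 mM, if each unit takes one pre-initiator unit before it starts a chain. That debit is a bet. At double the loading, zeta holds 2.37 times beta's monomer in chains, more than the loading ratio, which suggests a fixed loss. But beta's 12.7% and epsilon's 11.9% lie within scatter of each other. The balance is 0.470 mM: the net charge C, pre-initiator charged less impurity charged, my count of chains begun. Beta's reading gives 17.8 mM in chains, so I expect a length of 37.8. The length asked needs 0.0889 mM of chains, far below C, so my answer is no.

The forecast also says no, but gives 30, shorter than mine, holding that “impurity barely affects rate”.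

The flask gives no and 49.7, with 15.1% in chains.

    monomer in chains + living end → free monomer + living end, rate k1*[living end] as long as [monomer in chains] is above zero (k = 0.0110 /s)
    initiator + impurity → spent initiator A (k = 26.0 /M/s)
    free monomer + initiator → living end + monomer in chains (k = 0.0600 /M/s)
    pre-initiator ⇌ initiator (K = 8.40, k = 6.70 × 10⁻⁴ /s)
    free monomer + living end → monomer in chains + living end, rate k5*[living end]*[free monomer] (k = 0.410 /M/s)
    living end → dead end B (k = 4.70 × 10⁻⁴ /s)

Living end plus dead end B in this flask come to 0.425 mM, below C, and its monomer in chains over C gives 44.9. The neighbour flask, charged with 0.56 M of free monomer and the same impurity concentration, has C = 2.57 mM. Its 63.1% in chains over C gives 137. There, 2.19 mM of chains have begun, and the length is 161.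

The earlier runs and the new flask are calculated for substances that don't exist, noise included.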